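The numbering is that of benzofuran-2-one (O1, C2, C3, C3a, C4–C7, C7a; side chain C1′–C4′), and the target is the trans-fused (3aR,4S,7aR,1′S) isomer.
Enabling feature: the fully substituted C5=C6 alkene of the six-membered ring bears C1′ directly. C5 and C1′ can therefore come from one alkyne, and the C1′ methyl from the CH2 that a C6 methylidene gives up.
Retrosynthetic cuts, in order: the acetate and isobutyrate C–O bonds and the C3 methylidene; the C1′–H bond (back to C1′=CH2); C5=C6 together with C1′=CH2 (ring-closing enyne metathesis); C4–C5 (acyl–alkynyl coupling); C3a–C7a and O1–C2 (aldol, lactonisation); C7–C7a (allylation of formaldehyde).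
Forward: the butyrolactone ring arises first, the alkyne arm is joined at C4, the cyclohexene ring is closed on the trans lactone, and the two esters go on last.
Stereochemistry: C3a and C7a come from an Evans syn boron aldol under (4S)-4-benzyloxazolidinone control. C4 comes from (S,S)-TsDPEN–ruthenium transfer hydrogenation of an ynone. C1′ comes from an iridium hydrogenation steered by the C6 hydroxymethyl group and the C4 silyl ether.

Key step: step 12

Remark: in the trans-fused half-chair the C4 oxygen (β, on the face of H7a) is taken to be pseudoaxial, and the facial analysis of step 14 rests on this conformation.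

Abbreviations: TBS = tert-butyldimethylsilyl; TBDPS = tert-butyldiphenylsilyl; SIMes = 1,3-dimesitylimidazolidin-2-ylidene.

Step 1
Reactants: 1 2-methylenepropane-1,3-diol
Product: 3 2-[(tert-butyldimethylsilyloxy)methyl]prop-2-en-1-ol, via monosodium alkoxide 2 (not isolated)
Conditions: NaH (1 equiv), THF, 0 °C → rt; TBSCl (1 equiv), rt
Reagents that add atoms: tert-butyldimethylsilyl chloride, CC(C)(C)[Si](C)(C)Cl
Why: Monosilylation of a symmetrical diol through its sparingly soluble monosodium alkoxide, which should be silylated faster than it passes into the dialkoxide, so that only one of the two equivalent allylic hydroxyls is capped.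

Step 2
Reactants: 3 2-[(tert-butyldimethylsilyloxy)methyl]prop-2-en-1-ol
Product: 4 {[2-(bromomethyl)prop-2-en-1-yl]oxy}(tert-butyl)dimethylsilane
Conditions: CBr4, PPh3, CH2Cl2, 0 °C
Reagents that add atoms: carbon tetrabromide, BrC(Br)(Br)Br
Why: Appel bromination displaces the alkoxyphosphonium group under neutral conditions that spare the silyl ether, and direct and allylic displacement lead to the same bromide.

Step 3
Reactants: 4 {[2-(bromomethyl)prop-2-en-1-yl]oxy}(tert-butyl)dimethylsilane; 5 formaldehyde (37 % aqueous solution)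
Product: 7 3-[(tert-butyldimethylsilyloxy)methyl]but-3-en-1-ol, via allylzinc bromide 6 (not isolated)
Conditions: Zn dust, THF/sat. aq NH4Cl, 0 °C → rt
Reagents that add atoms: none
Why: Aqueous zinc Barbier allylation of formaldehyde adds the carbon that becomes C7a, and because the 2-substituted allylzinc has two equivalent CH2 termini only one homoallylic alcohol can form.

Step 4
Reactants: 7 3-[(tert-butyldimethylsilyloxy)methyl]but-3-en-1-ol
Product: 8 3-[(tert-butyldimethylsilyloxy)methyl]but-3-enal
Conditions: Dess–Martin periodinane, CH2Cl2, 0 °C → rt; short silica plug, used at once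
Reagents that add atoms: none
Why: Dess–Martin oxidation works without base or strong acid, so the β,γ-unsaturated aldehyde should not slip into conjugation before it is used.

Step 5
Reactants: 9 (4S)-4-benzyl-1,3-oxazolidin-2-one; 10 methyl 4-chloro-4-oxobutanoate
Product: 11 methyl 4-[(4S)-4-benzyl-2-oxo-1,3-oxazolidin-3-yl]-4-oxobutanoate
Conditions: Et3N, DMAP (cat), CH2Cl2, 0 °C → rt
Reagents that add atoms: none
Why: DMAP-catalysed N-acylation of the oxazolidinone by the acid chloride end of the succinate half-ester gives the imide and leaves the methyl ester as the later lactone carbonyl C2.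

Step 6
Reactants: 12 pent-4-yn-1-ol
Product: 13 tert-butyl(pent-4-yn-1-yloxy)diphenylsilane
Conditions: TBDPSCl, imidazole, CH2Cl2, rt
Reagents that add atoms: tert-butyldiphenylsilyl chloride, CC(C)(C)[Si](Cl)(c1ccccc1)c1ccccc1
Why: Imidazole-promoted silylation installs on the C4′ oxygen a group that outlasts the later selective removal of a primary TBS ether and falls together with the C4 TBS ether at the end.

Step 7
Reactants: 11 methyl 4-[(4S)-4-benzyl-2-oxo-1,3-oxazolidin-3-yl]-4-oxobutanoate; 8 3-[(tert-butyldimethylsilyloxy)methyl]but-3-enal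
Product: 16 (4S)-4-benzyl-3-{[(2R,3S)-2-{2-[(tert-butyldimethylsilyloxy)methyl]prop-2-en-1-yl}-5-oxooxolan-3-yl]carbonyl}-1,3-oxazolidin-2-one (trans lactone imide), via (Z)-dibutylboron enolate 14 (not isolated), via open syn-aldol hydroxy ester 15 (not isolated)
Conditions: Bu2BOTf, i-Pr2NEt, CH2Cl2, 0 °C; 8, −78 → 0 °C; pH 7 buffer, MeOH, 30 % H2O2, 0 °C; then PPTS (cat), CH2Cl2, rt
Reagents that add atoms: none
Why: Evans syn aldol, in which the imide is enolised selectively to the (Z)-boron enolate and reacts through a Zimmerman–Traxler chair on the face away from the benzyl group, sets C3a and C7a, and closure of the new C7a hydroxyl on the methyl ester turns the syn aldol into the trans lactone, while addition of 8 to the preformed enolate at −78 °C leaves little chance for alkene migration.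

Step 8
Reactants: 16 trans lactone imide
Product: 18 (2R,3S)-2-{2-[(tert-butyldimethylsilyloxy)methyl]prop-2-en-1-yl}-5-oxooxolane-3-carboxylic acid, via peroxy acid 17 (not isolated)
Conditions: LiOH, 30 % H2O2, THF/H2O, 0 °C; aq Na2SO3; 1 M HCl to pH 3
Reagents that add atoms: hydrogen peroxide (acting as LiOOH), OO
Why: Lithium hydroperoxide cleavage of the N-acyloxazolidinone attacks the exocyclic imide carbonyl, sulfite reduces the peroxy acid, and any lactone opened on the way recloses on acidification because only the C2 carboxyl can form a five-membered ring with the C7a hydroxyl.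

Step 9
Reactants: 18 (2R,3S)-lactone acid; 13 tert-butyl(pent-4-yn-1-yloxy)diphenylsilane
Product: 22 (4S,5R)-4-[6-(tert-butyldiphenylsilyloxy)hex-2-ynoyl]-5-{2-[(tert-butyldimethylsilyloxy)methyl]prop-2-en-1-yl}oxolan-2-one (ynone), via acid chloride 19 (not isolated), via lithium acetylide 20 (not isolated), via alkynylzinc chloride 21 (not isolated)
Conditions: 18, 1-chloro-N,N,2-trimethylprop-1-en-1-amine, CH2Cl2, 0 °C → rt; separately 13, n-BuLi, THF, −78 °C, then ZnCl2, 0 °C; combine, Pd(PPh3)4 (5 mol %), THF, 0 °C → rt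
Reagents that add atoms: none
Why: Negishi acylation (zerovalent palladium inserts into the acyl chloride, zinc passes on the alkynyl group and reductive elimination forms C4–C5) uses a nucleophile too mild to touch the butyrolactone, which a lithium acetylide acting on an amide derivative would attack, and the absence of amine base protects the β-acyloxy ketone from elimination.

Step 10
Reactants: 22 ynone
Product: 23 (4R,5R)-4-[(1S)-6-(tert-butyldiphenylsilyloxy)-1-hydroxyhex-2-yn-1-yl]-5-{2-[(tert-butyldimethylsilyloxy)methyl]prop-2-en-1-yl}oxolan-2-one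
Conditions: Ru(η6-p-cymene)[(S,S)-TsNCHPhCHPhNH] (5 mol %), i-PrOH, rt
Reagents that add atoms: none
Why: Noyori asymmetric transfer hydrogenation of an acetylenic ketone passes hydride and proton to C=O in an outer-sphere six-membered transition state in which the alkyne sits next to the arene ligand, so the (S,S) catalyst should give the (4S) carbinol under catalyst control while alkyne, alkene and lactone stay untouched in neutral 2-propanol.

Step 11
Reactants: 23 (4S)-propargylic alcohol
Product: 24 (4S,5R)-4-[(1S)-1-(tert-butyldimethylsilyloxy)-6-(tert-butyldiphenylsilyloxy)hex-2-yn-1-yl]-5-{2-[(tert-butyldimethylsilyloxy)methyl]prop-2-en-1-yl}oxolan-2-one (1,7-enyne)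
Conditions: TBSOTf, 2,6-lutidine, CH2Cl2, −78 → 0 °C
Reagents that add atoms: tert-butyldimethylsilyl triflate, CC(C)(C)[Si](C)(C)OS(=O)(=O)C(F)(F)F
Why: Silyl triflate silylation caps the hindered C4 hydroxyl, which blocks lactone transposition and carbene decomposition in step 12 and provides the bulky pseudoaxial group that step 14 relies on.

Step 12
Reactants: 24 1,7-enyne
Product: 25 (3aS,4S,7aR)-4-(tert-butyldimethylsilyloxy)-6-[(tert-butyldimethylsilyloxy)methyl]-5-[5-(tert-butyldiphenylsilyloxy)pent-1-en-2-yl]-3a,4,7,7a-tetrahydro-1-benzofuran-2(3H)-one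
Conditions: RuCl2(=CHPh)(PCy3)(SIMes) (second-generation Grubbs catalyst, 10 mol % in two portions), ethylene (1 atm), toluene (0.005 M), 80 °C
Reagents that add atoms: none
Why: Ethylene turns the benzylidene into a ruthenium methylidene, which adds across C5≡C1′ with CH2 on C1′ and ruthenium on C5; the ruthenacyclobutene opens to a vinylcarbene, and [2+2] addition and cycloreversion of this carbene with the C6 methylidene create C5=C6 and hand the methylidene back to the metal. The closest known reaction type is the ring-closing enyne metathesis of 1,7-enynes to 1-alkenylcyclohexenes under an ethylene atmosphere with NHC-bearing ruthenium carbenes, a class that includes internal alkynes and 1,1-disubstituted alkenes, although a fully substituted ring alkene sits at its demanding end. The cyclohexene ring closes in the exo mode, so that only C5 of the alkyne becomes a ring atom and C1′ is left outside as the methylidene end of a 1,3-diene. No stereocentre is created; C3a, C4 and C7a are carried through a neutral isomerisation, and the geometry of the new alkene is dictated by the ring. The step needs CH2 delivery to C1′, six- rather than seven-membered closure, and capture of the carbene by the tethered alkene instead of by ethylene. The trans lactone holds the C4 and C7 arms close to gauche and so brings C5 and C6 within reach, the six-membered closure is kinetically ahead of the seven-membered one, and one atmosphere of ethylene at 80 °C should regenerate the methylidene without outrunning the intramolecular step.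

Step 13
Reactants: 25 bicyclic diene tris-silyl ether
Product: 26 (3aS,4S,7aR)-4-(tert-butyldimethylsilyloxy)-5-[5-(tert-butyldiphenylsilyloxy)pent-1-en-2-yl]-6-(hydroxymethyl)-3a,4,7,7a-tetrahydro-1-benzofuran-2(3H)-one
Conditions: HF·pyridine, pyridine, THF, 0 °C
Reagents that add atoms: none
Why: Selective desilylation with buffered HF·pyridine should cleave the primary allylic TBS ether well before the hindered secondary C4 TBS ether and the more robust TBDPS ether, and the buffered medium avoids ionisation of the dienylic positions.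

Step 14
Reactants: 26 dienyl primary alcohol
Product: 27 (3aS,4S,7aR)-4-(tert-butyldimethylsilyloxy)-5-[(2S)-5-(tert-butyldiphenylsilyloxy)pentan-2-yl]-6-(hydroxymethyl)-3a,4,7,7a-tetrahydro-1-benzofuran-2(3H)-one
Conditions: [Ir(cod)(PCy3)(py)]PF6 (5 mol %), H2 (1 atm), CH2Cl2, 0 °C → rt
Reagents that add atoms: none
Why: Hydroxyl-directed hydrogenation with the cationic Crabtree iridium catalyst anchors the metal on the C6 hydroxymethyl oxygen, so it meets the twisted 1,1-disubstituted C1′ alkene only on the flank that faces C6, while the pseudoaxial β-silyloxy group at C4 keeps the bulkier C2′ methylene on the α face and the methylidene on the β face, so hydrogen should land on C1′ in the (S) sense (anchoring on a free C4 hydroxyl would expose the opposite flank of the same rotamer, which is why C4 stays protected), and the tetrasubstituted C5=C6 alkene is far slower to react.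

Step 15
Reactants: 27 saturated side-chain alcohol
Product: 31 (3aS,4S,7aR)-4-(tert-butyldimethylsilyloxy)-5-[(2S)-5-(tert-butyldiphenylsilyloxy)pentan-2-yl]-6-(hydroxymethyl)-3-methylidene-3a,4,7,7a-tetrahydro-1-benzofuran-2(3H)-one, via dilithium alkoxide enolate 28 (not isolated), via Mannich base 29 (not isolated), via methiodide 30 (not isolated)
Conditions: lithium diisopropylamide (2.5 equiv), THF, −78 °C; dimethyl(methylidene)ammonium iodide, −78 °C → rt; H2O; then MeI, MeOH, rt; then aq NaHCO3, CH2Cl2, rt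
Reagents that add atoms: dimethyl(methylidene)ammonium iodide (Eschenmoser's salt), C=[N+](C)C.[I-]
Why: Lactone α-methylenation by the Mannich route (enolate aminomethylation, quaternisation, β-elimination) is run on the alkoxide enolate so that no extra protecting step is needed, the remote C6 alkoxide cannot reach the lactone carbonyl, and C3a is not touched because only C3 is deprotonated.

Step 16
Reactants: 31 α-methylidene lactone alcohol
Product: 32 {(3aS,4S,7aR)-4-(tert-butyldimethylsilyloxy)-5-[(2S)-5-(tert-butyldiphenylsilyloxy)pentan-2-yl]-3-methylidene-2-oxo-2,3,3a,4,7,7a-hexahydro-1-benzofuran-6-yl}methyl 2-methylpropanoate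
Conditions: i-PrCOCl, pyridine, CH2Cl2, 0 °C
Reagents that add atoms: isobutyryl chloride, CC(C)C(=O)Cl
Why: Acylation of the only free hydroxyl with an acid chloride and pyridine places the isobutyrate on the C6 hydroxymethyl group after all enolate chemistry is finished.

Step 17
Reactants: 32 isobutyrate bis-silyl ether
Product: 33 {(3aR,4S,7aR)-4-hydroxy-5-[(2S)-5-hydroxypentan-2-yl]-3-methylidene-2-oxo-2,3,3a,4,7,7a-hexahydro-1-benzofuran-6-yl}methyl 2-methylpropanoate
Conditions: HF·pyridine, THF, 0 °C → rt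
Reagents that add atoms: none
Why: Global fluoride-mediated desilylation under mildly acidic conditions removes the C4 TBS and C4′ TBDPS groups together and avoids the basic fluoride sources that could add to the methylidene lactone, move acyl groups or transpose the lactone.

Step 18
Reactants: 33 diol
Product: 34 {(3aR,4S,7aR)-5-[(2S)-5-acetoxypentan-2-yl]-4-hydroxy-3-methylidene-2-oxo-2,3,3a,4,7,7a-hexahydro-1-benzofuran-6-yl}methyl 2-methylpropanoate (CNP0246650.1)
Conditions: AcCl (1.1 equiv), 2,4,6-collidine, CH2Cl2, −78 °C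
Reagents that add atoms: acetyl chloride, CC(=O)Cl
Why: Chemoselective acetylation of a primary over a secondary alcohol with acetyl chloride and collidine at low temperature should take the unhindered C4′ hydroxyl only, since the pseudoaxial C4 hydroxyl is wedged between C3a and the branched C5 substituent.

Compound list
1 | 2-methylenepropane-1,3-diol | C=C(CO)CO | starting material
2 | sodium 2-(hydroxymethyl)prop-2-en-1-olate | C=C(CO)C[O-].[Na+] | intermediate
3 | 2-[(tert-butyldimethylsilyloxy)methyl]prop-2-en-1-ol | C=C(CO)CO[Si](C)(C)C(C)(C)C | intermediate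
4 | {[2-(bromomethyl)prop-2-en-1-yl]oxy}(tert-butyl)dimethylsilane | C=C(CBr)CO[Si](C)(C)C(C)(C)C | intermediate
5 | formaldehyde | C=O | starting material
6 | {2-[(tert-butyldimethylsilyloxy)methyl]prop-2-en-1-yl}zinc bromide | C=C(C[Zn]Br)CO[Si](C)(C)C(C)(C)C | intermediate
7 | 3-[(tert-butyldimethylsilyloxy)methyl]but-3-en-1-ol | C=C(CCO)CO[Si](C)(C)C(C)(C)C | intermediate
8 | 3-[(tert-butyldimethylsilyloxy)methyl]but-3-enal | C=C(CC=O)CO[Si](C)(C)C(C)(C)C | intermediate
9 | (4S)-4-benzyl-1,3-oxazolidin-2-one | O=C1N[C@@H](Cc2ccccc2)CO1 | starting material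
10 | methyl 4-chloro-4-oxobutanoate | COC(=O)CCC(=O)Cl | starting material
11 | methyl 4-[(4S)-4-benzyl-2-oxo-1,3-oxazolidin-3-yl]-4-oxobutanoate | COC(=O)CCC(=O)N1[C@@H](Cc2ccccc2)COC1=O | intermediate
12 | pent-4-yn-1-ol | C#CCCCO | starting material
13 | tert-butyl(pent-4-yn-1-yloxy)diphenylsilane | C#CCCCO[Si](c1ccccc1)(c1ccccc1)C(C)(C)C | intermediate
14 | (Z)-dibutylboron enolate of 11 | COC(=O)C/C=C(\OB(CCCC)CCCC)N1[C@@H](Cc2ccccc2)COC1=O | intermediate
15 | methyl (3S,4R)-3-{[(4S)-4-benzyl-2-oxo-1,3-oxazolidin-3-yl]carbonyl}-6-[(tert-butyldimethylsilyloxy)methyl]-4-hydroxyhept-6-enoate | COC(=O)C[C@H](C(=O)N1[C@@H](Cc2ccccc2)COC1=O)[C@H](O)CC(=C)CO[Si](C)(C)C(C)(C)C | intermediate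
16 | (4S)-4-benzyl-3-{[(2R,3S)-2-{2-[(tert-butyldimethylsilyloxy)methyl]prop-2-en-1-yl}-5-oxooxolan-3-yl]carbonyl}-1,3-oxazolidin-2-one | O=C1O[C@H](CC(=C)CO[Si](C)(C)C(C)(C)C)[C@H](C1)C(=O)N1[C@@H](Cc2ccccc2)COC1=O | intermediate
17 | (2R,3S)-2-{2-[(tert-butyldimethylsilyloxy)methyl]prop-2-en-1-yl}-5-oxooxolane-3-carboperoxoic acid | O=C1O[C@H](CC(=C)CO[Si](C)(C)C(C)(C)C)[C@H](C1)C(=O)OO | intermediate
18 | (2R,3S)-2-{2-[(tert-butyldimethylsilyloxy)methyl]prop-2-en-1-yl}-5-oxooxolane-3-carboxylic acid | O=C1O[C@H](CC(=C)CO[Si](C)(C)C(C)(C)C)[C@H](C1)C(=O)O | intermediate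
19 | (2R,3S)-2-{2-[(tert-butyldimethylsilyloxy)methyl]prop-2-en-1-yl}-5-oxooxolane-3-carbonyl chloride | O=C1O[C@H](CC(=C)CO[Si](C)(C)C(C)(C)C)[C@H](C1)C(=O)Cl | intermediate
20 | [5-(tert-butyldiphenylsilyloxy)pent-1-yn-1-yl]lithium | [Li]C#CCCCO[Si](c1ccccc1)(c1ccccc1)C(C)(C)C | intermediate
21 | [5-(tert-butyldiphenylsilyloxy)pent-1-yn-1-yl]zinc chloride | Cl[Zn]C#CCCCO[Si](c1ccccc1)(c1ccccc1)C(C)(C)C | intermediate
22 | (4S,5R)-4-[6-(tert-butyldiphenylsilyloxy)hex-2-ynoyl]-5-{2-[(tert-butyldimethylsilyloxy)methyl]prop-2-en-1-yl}oxolan-2-one | O=C1O[C@H](CC(=C)CO[Si](C)(C)C(C)(C)C)[C@H](C1)C(=O)C#CCCCO[Si](c1ccccc1)(c1ccccc1)C(C)(C)C | intermediate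
23 | (4R,5R)-4-[(1S)-6-(tert-butyldiphenylsilyloxy)-1-hydroxyhex-2-yn-1-yl]-5-{2-[(tert-butyldimethylsilyloxy)methyl]prop-2-en-1-yl}oxolan-2-one | O=C1O[C@H](CC(=C)CO[Si](C)(C)C(C)(C)C)[C@H](C1)[C@H](O)C#CCCCO[Si](c1ccccc1)(c1ccccc1)C(C)(C)C | intermediate
24 | (4S,5R)-4-[(1S)-1-(tert-butyldimethylsilyloxy)-6-(tert-butyldiphenylsilyloxy)hex-2-yn-1-yl]-5-{2-[(tert-butyldimethylsilyloxy)methyl]prop-2-en-1-yl}oxolan-2-one | O=C1O[C@H](CC(=C)CO[Si](C)(C)C(C)(C)C)[C@H](C1)[C@H](O[Si](C)(C)C(C)(C)C)C#CCCCO[Si](c1ccccc1)(c1ccccc1)C(C)(C)C | intermediate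
25 | (3aS,4S,7aR)-4-(tert-butyldimethylsilyloxy)-6-[(tert-butyldimethylsilyloxy)methyl]-5-[5-(tert-butyldiphenylsilyloxy)pent-1-en-2-yl]-3a,4,7,7a-tetrahydro-1-benzofuran-2(3H)-one | C1C(=O)O[C@@H]2CC(CO[Si](C)(C)C(C)(C)C)=C(C(=C)CCCO[Si](c3ccccc3)(c3ccccc3)C(C)(C)C)[C@@H](O[Si](C)(C)C(C)(C)C)[C@@H]12 | intermediate
26 | (3aS,4S,7aR)-4-(tert-butyldimethylsilyloxy)-5-[5-(tert-butyldiphenylsilyloxy)pent-1-en-2-yl]-6-(hydroxymethyl)-3a,4,7,7a-tetrahydro-1-benzofuran-2(3H)-one | C1C(=O)O[C@@H]2CC(CO)=C(C(=C)CCCO[Si](c3ccccc3)(c3ccccc3)C(C)(C)C)[C@@H](O[Si](C)(C)C(C)(C)C)[C@@H]12 | intermediate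
27 | (3aS,4S,7aR)-4-(tert-butyldimethylsilyloxy)-5-[(2S)-5-(tert-butyldiphenylsilyloxy)pentan-2-yl]-6-(hydroxymethyl)-3a,4,7,7a-tetrahydro-1-benzofuran-2(3H)-one | C1C(=O)O[C@@H]2CC(CO)=C([C@@H](C)CCCO[Si](c3ccccc3)(c3ccccc3)C(C)(C)C)[C@@H](O[Si](C)(C)C(C)(C)C)[C@@H]12 | intermediate
28 | dilithium alkoxide enolate of 27 (C2–O and C6–CH2–O lithiated, C2=C3) | C1=C(O[Li])O[C@@H]2CC(CO[Li])=C([C@@H](C)CCCO[Si](c3ccccc3)(c3ccccc3)C(C)(C)C)[C@@H](O[Si](C)(C)C(C)(C)C)[C@@H]12 | intermediate
29 | 3-[(dimethylamino)methyl] derivative of 27 (C3 configuration open) | CN(C)CC1C(=O)O[C@@H]2CC(CO)=C([C@@H](C)CCCO[Si](c3ccccc3)(c3ccccc3)C(C)(C)C)[C@@H](O[Si](C)(C)C(C)(C)C)[C@@H]12 | intermediate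
30 | trimethylammoniomethyl iodide derived from 29 | C[N+](C)(C)CC1C(=O)O[C@@H]2CC(CO)=C([C@@H](C)CCCO[Si](c3ccccc3)(c3ccccc3)C(C)(C)C)[C@@H](O[Si](C)(C)C(C)(C)C)[C@@H]12.[I-] | intermediate
31 | (3aS,4S,7aR)-4-(tert-butyldimethylsilyloxy)-5-[(2S)-5-(tert-butyldiphenylsilyloxy)pentan-2-yl]-6-(hydroxymethyl)-3-methylidene-3a,4,7,7a-tetrahydro-1-benzofuran-2(3H)-one | C=C1C(=O)O[C@@H]2CC(CO)=C([C@@H](C)CCCO[Si](c3ccccc3)(c3ccccc3)C(C)(C)C)[C@@H](O[Si](C)(C)C(C)(C)C)[C@@H]12 | intermediate
32 | {(3aS,4S,7aR)-4-(tert-butyldimethylsilyloxy)-5-[(2S)-5-(tert-butyldiphenylsilyloxy)pentan-2-yl]-3-methylidene-2-oxo-2,3,3a,4,7,7a-hexahydro-1-benzofuran-6-yl}methyl 2-methylpropanoate | C=C1C(=O)O[C@@H]2CC(COC(=O)C(C)C)=C([C@@H](C)CCCO[Si](c3ccccc3)(c3ccccc3)C(C)(C)C)[C@@H](O[Si](C)(C)C(C)(C)C)[C@@H]12 | intermediate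
33 | {(3aR,4S,7aR)-4-hydroxy-5-[(2S)-5-hydroxypentan-2-yl]-3-methylidene-2-oxo-2,3,3a,4,7,7a-hexahydro-1-benzofuran-6-yl}methyl 2-methylpropanoate | C=C1C(=O)O[C@@H]2CC(COC(=O)C(C)C)=C([C@@H](C)CCCO)[C@@H](O)[C@@H]12 | intermediate
34 | {(3aR,4S,7aR)-5-[(2S)-5-acetoxypentan-2-yl]-4-hydroxy-3-methylidene-2-oxo-2,3,3a,4,7,7a-hexahydro-1-benzofuran-6-yl}methyl 2-methylpropanoate (CNP0246650.1) | C=C1C(=O)O[C@@H]2CC(COC(=O)C(C)C)=C([C@@H](C)CCCOC(C)=O)[C@@H](O)[C@@H]12 | target

Total step count: 18. Longest linear sequence: 16 (steps 1–4, then 7–18).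

Steps most likely to fail

Step 12. The hindered vinylcarbene may be intercepted by ethylene, or the methylidene may add to the alkyne the other way round. In both cases ring closure stalls and open-chain material builds up. The closure would then be divided into two operations that make the same bonds. Setting out from 24, cross enyne metathesis with ethylene (RuCl2(=CHPh)(PCy3)(SIMes), ethylene, CH2Cl2, rt → 40 °C) is driven to completion to give the acyclic triene lactone F1. Diene ring-closing metathesis then joins its C5 and C6 methylidenes with the less encumbered carbene RuCl2(=CH-C6H4-2-O-i-Pr)[1,3-bis(2-methylphenyl)imidazolidin-2-ylidene] in toluene at 80–100 °C under an argon sparge. This comes back to the route at 25.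

Step 14. Facial selectivity at C1′ may be poor if both rotamers of the twisted diene are hydrogenated. The alkene may also migrate along the diene, or the allylic hydroxyl may draw the catalyst onto C5=C6. Stereocontrol would then be handed from the substrate to the catalyst. Setting out from 25, which has no free hydroxyl, asymmetric hydrogenation would use a chiral iridium P,N complex, [Ir(cod)(t-Bu-PHOX)]B[3,5-(CF3)2C6H3]4. The enantiomeric form chosen is the one that reinforces the steric bias of the C4 silyl ether. This should give the saturated tris-silyl ether F2. Buffered HF·pyridine then frees the C6 hydroxymethyl group and the route is rejoined at 27.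

Step 9. The acid chloride may be lost through ketene formation or decarbonylation on palladium, and the β-acyloxy ketone may open by elimination during the coupling. The C4–C5 bond would then be made by 1,2-addition to an aldehyde.
- Setting out from 18, isobutyl chloroformate and N-methylmorpholine (THF, −20 °C) give the mixed carbonic anhydride F3.
- NaBH4 in THF/MeOH reduces it to the hydroxymethyl lactone F4. Borane is avoided because of the methylidene.
- Dess–Martin oxidation gives the formyl lactone F5.
- One equivalent of lithium acetylide 20 (THF, −78 °C) adds to the aldehyde faster than to the lactone and gives the C4-epimeric propargylic alcohols F6.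
- A second Dess–Martin oxidation erases the unselective centre, and the route is rejoined at 22.

Further compounds
F1 | step 12 | (4S,5R)-4-[(1S)-1-(tert-butyldimethylsilyloxy)-6-(tert-butyldiphenylsilyloxy)-2,3-dimethylidenehexyl]-5-{2-[(tert-butyldimethylsilyloxy)methyl]prop-2-en-1-yl}oxolan-2-one | O=C1O[C@H](CC(=C)CO[Si](C)(C)C(C)(C)C)[C@H](C1)[C@H](O[Si](C)(C)C(C)(C)C)C(=C)C(=C)CCCO[Si](c1ccccc1)(c1ccccc1)C(C)(C)C
F2 | step 14 | (3aS,4S,7aR)-4-(tert-butyldimethylsilyloxy)-6-[(tert-butyldimethylsilyloxy)methyl]-5-[(2S)-5-(tert-butyldiphenylsilyloxy)pentan-2-yl]-3a,4,7,7a-tetrahydro-1-benzofuran-2(3H)-one | C1C(=O)O[C@@H]2CC(CO[Si](C)(C)C(C)(C)C)=C([C@@H](C)CCCO[Si](c3ccccc3)(c3ccccc3)C(C)(C)C)[C@@H](O[Si](C)(C)C(C)(C)C)[C@@H]12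
F3 | step 9 | (2R,3S)-2-{2-[(tert-butyldimethylsilyloxy)methyl]prop-2-en-1-yl}-5-oxooxolane-3-carboxylic isobutyl carbonic anhydride | O=C1O[C@H](CC(=C)CO[Si](C)(C)C(C)(C)C)[C@H](C1)C(=O)OC(=O)OCC(C)C
F4 | step 9 | (4R,5R)-5-{2-[(tert-butyldimethylsilyloxy)methyl]prop-2-en-1-yl}-4-(hydroxymethyl)oxolan-2-one | O=C1O[C@H](CC(=C)CO[Si](C)(C)C(C)(C)C)[C@H](C1)CO
F5 | step 9 | (2R,3S)-2-{2-[(tert-butyldimethylsilyloxy)methyl]prop-2-en-1-yl}-5-oxooxolane-3-carbaldehyde | O=C1O[C@H](CC(=C)CO[Si](C)(C)C(C)(C)C)[C@H](C1)C=O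
F6 | step 9 | 4-[6-(tert-butyldiphenylsilyloxy)-1-hydroxyhex-2-yn-1-yl]-5-{2-[(tert-butyldimethylsilyloxy)methyl]prop-2-en-1-yl}oxolan-2-one, trans lactone as in 23, both carbinol epimers | O=C1O[C@H](CC(=C)CO[Si](C)(C)C(C)(C)C)[C@H](C1)C(O)C#CCCCO[Si](c1ccccc1)(c1ccccc1)C(C)(C)C
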